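Readings and results are calculated with constants of no real substance.

I watched the slope first.

| setting | noon | spring | violet | blue |
|---|---|---|---|---|
| free monomer | 0.017 M | 0.061 M | 0.020 M | 0.080 M |
| initiator | 1 mM | 1 mM | 1.0 mM | 1.0 mM |
| remark | run made earlier | run made earlier |  |  |
| time |  |  | 2.5 d | 2.5 d |

| run | time / h | monomer in chains / % |
|---|---|---|
| noon | 2.50 | 0.6 |
| noon | 5.00 | 1.3 |
| noon | 8.00 | 2.6 |
| noon | 15.0 | 7.0 |
| noon | 30.0 | 20.6 |
| spring | 6.00 | 4.4 |
| spring | 12.0 | 11.2 |
| spring | 20.0 | 22.8 |
| spring | 25.0 | 29.6 |
| spring | 30.0 | 35.9 |

(scatter of a reading: 0.3 percentage points)

- the average divides the monomer in chains by the number of chains begun, living and dead together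
- what was read earlier has a scatter of 0.3 percentage points, one standard deviation
- the earlier runs do not show the number of chains; that part of a forecast is a guess

- which of the two ends with the longer chains by the average number of monomer units in a chain (chains begun, living or dead) ("neither" if they lie within 10%) (violet / blue / neither)
- average number of monomer units in a chain (chains begun, living or dead) at the end, violet
- average number of monomer units in a chain (chains begun, living or dead) at the end, blue

In the spring run the logarithm of free monomer charged over free monomer left climbs slowly and then straightens. Between 25.0 h and 30.0 h the spring run gives the full-speed rate A, the fraction of free monomer taken per hour once the chains stand, as 0.0187 h⁻¹. Violet and blue charge the same initiator as spring, so I froze A for both and treated the loss as pseudo-first-order. I read the run-in from the first spring reading: with a slope growing in step with time, the start time τ is A times the squared time, over twice the logarithm there, or 7.50 h. I took τ as inverse to free monomer, as the early slopes suggested.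

The ladder, fastest first, was blue's τ of 5.72 h, violet's τ of 22.9 h, the monomer time 1/A of 53.3 h, and the run of 60 h. I let initiator fall with time constant τ, and each flask lost τ times the share used. On that reckoning violet used 92.7% of its initiator and converted 51.7% of its free monomer. On the same reckoning blue used >99.9% of its initiator and converted 63.9% of its free monomer. The earlier runs show no chains, so one chain per initiator used is a guess. It gave averages of 11.1 for violet and 51.1 for blue.

The forecast said blue, with 12 for violet (9 to 15) and 52 for blue (42 to 63), adding “Chain count is assumed, not observed”; both my figures stood below its own.

Violet came to 13.5 and blue to 47.9, so blue had the longer chains. At the end violet held 30.6% of its own initiator and blue 1.76%.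

    free monomer + living end → monomer in chains + living end, rate k1*[living end]*[free monomer] (k = 29.2 M⁻¹ h⁻¹)
    2 living end → dead end (k = 18.7 M⁻¹ h⁻¹)
    free monomer + initiator → living end + monomer in chains (k = 1.28 M⁻¹ h⁻¹)
    free monomer → decomposition product (k = 1.44 × 10⁻⁴ h⁻¹)

For a neighbour of violet charged with 0.050 M free monomer, I reckoned τ as 9.15 h. Reckoning 99.9% of initiator used, A gave 61.5% converted and an average of 30.8. That flask gave 30.4, with 7.1% of its initiator left.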